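**Plan**

- Prostanoid numbering is used throughout (C1 ester carbon, C8–C12 ring, C9 ketone, C10 bromide, C12 carbinol, C13–C20 octenyl). The enabling feature: the cyclopentenone C8–C12 carries C7 as an exocyclic trigonal carbon on C8, between the C9 ketone and the oxygenated C12. C7, C8, C12, C11, C10 and C9 can therefore be the ring of a 2,3-epoxycyclohex-5-enone oxygenated at C4 (epoxide on C7/C8, C12 the tertiary carbinol); moving the acyl carbon C9 from C7 to C8 contracts it to the target ring.
- Retrosynthetic cuts: C6–C7 (alkenyl–alkenyl coupling at a C7 enol triflate); C8–C9 (1,2-acyl shift, i.e. back to the epoxy enone); C10–Br; the C14=C15 π bond (alkyne); C15–C16 and C12–C13 (acetylide alkylation, propargylation of an epoxy quinone monoketal); the C7–O–C8 epoxide.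
- Forward: the six-membered ring is bought as a quinone monoketal. It is epoxidised, C13–C15 and C16–C20 are attached at C12, the C9 ketone is released, C12–O is trifluoroacetylated, C10 is brominated and the alkyne is semihydrogenated. The five-membered ring then forms by contraction, and the C1–C6 chain is joined last.
- Stereochemistry: a C2-symmetric (2R,4R)-pentanediol ketal controls the epoxide (C7, C8); the propargyl nucleophile enters C12 anti to the epoxide (12S); 14Z comes from cis-hydrogenation; 7Z from the hydrogen-bonded enol and its lithium chelate, carried through a stereoretentive coupling; 5E from syn-hydroboration.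

Key step: step 9

Remark: the face of the enone that the (2R,4R)-acetal leaves open in step 2 is assumed to be the one giving the epoxide drawn; if the acetal favours the other face, (2S,4S)-pentane-2,4-diol is used and nothing else changes.

**Step 1**
Reactants: 1 4,4-dimethoxycyclohexa-2,5-dien-1-one; 2 (2R,4R)-pentane-2,4-diol
Product: 3 (2R,4R)-2,4-dimethyl-1,5-dioxaspiro[5.5]undeca-7,10-dien-9-one
Conditions: PPTS (cat.), toluene, 4 Å MS, 40 °C
Reagents that add atoms: none
Why: Acid-catalysed transketalisation of the quinone monoketal, driven by removal of methanol, exchanges the two methoxy groups for the C2-symmetric diol without touching its stereocentres.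

**Step 2**
Reactants: 3 (2R,4R)-2,4-dimethyl-1,5-dioxaspiro[5.5]undeca-7,10-dien-9-one
Product: 4 (1R,6S)-5,5-[(2R,4R)-pentane-2,4-diylbis(oxy)]-7-oxabicyclo[4.1.0]hept-3-en-2-one
Conditions: Ph3COOH (1.05 equiv), KN(SiMe3)2 (0.2 equiv), THF, −78 to −40 °C
Reagents that add atoms: trityl hydroperoxide, OOC(c1ccccc1)(c1ccccc1)c1ccccc1
Why: Weitz–Scheffer nucleophilic epoxidation in which the bulky trityl peroxide anion adds to the enone carbon next to the spiro centre from the face left open by the chiral dioxane (the two enone arms are homotopic by C2 symmetry, their faces diastereotopic) and the enolate closes onto O–O, which fixes C7 and C8; one equivalent of oxidant should stop at the mono-epoxide, and the minor diastereomer can be removed by chromatography.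

**Step 3**
Reactants: 4 (1R,6S)-5,5-[(2R,4R)-pentane-2,4-diylbis(oxy)]-7-oxabicyclo[4.1.0]hept-3-en-2-one; 5 3-bromoprop-1-yne
Product: 7 (1R,2S,6S)-2-(prop-2-yn-1-yl)-5,5-[(2R,4R)-pentane-2,4-diylbis(oxy)]-7-oxabicyclo[4.1.0]hept-3-en-2-ol, via allenylzinc bromide 6 (not isolated)
Conditions: 5, Zn dust, THF, 0 °C; solution transferred onto 4, THF, −78 to −20 °C; aq. NH4Cl
Reagents that add atoms: none
Why: Barbier-type propargylation in which allenylzinc bromide adds through its CH2 terminus (SE2′) to the C12 carbonyl in 1,2-fashion on the face anti to the neighbouring epoxide oxygen, giving the homopropargylic tertiary alcohol cis to the epoxide and so setting C12.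

**Step 4**
Reactants: 7 (1R,2S,6S)-2-(prop-2-yn-1-yl)-5,5-[(2R,4R)-pentane-2,4-diylbis(oxy)]-7-oxabicyclo[4.1.0]hept-3-en-2-ol; 8 1-iodopentane
Product: 10 (1R,2S,6S)-2-(oct-2-yn-1-yl)-5,5-[(2R,4R)-pentane-2,4-diylbis(oxy)]-7-oxabicyclo[4.1.0]hept-3-en-2-ol, via dilithium alkoxide acetylide 9 (not isolated)
Conditions: n-BuLi (2.1 equiv), THF, −78 °C; 8, DMPU, −78 °C to rt
Reagents that add atoms: none
Why: Alkylation of a lithium acetylide by a primary iodide in THF/DMPU, in which the hindered tertiary alkoxide is not alkylated and, being cis to the epoxide, cannot open it (no Payne rearrangement).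

**Step 5**
Reactants: 10 (1R,2S,6S)-2-(oct-2-yn-1-yl)-5,5-[(2R,4R)-pentane-2,4-diylbis(oxy)]-7-oxabicyclo[4.1.0]hept-3-en-2-ol
Product: 11 (1S,5S,6R)-5-hydroxy-5-(oct-2-yn-1-yl)-7-oxabicyclo[4.1.0]hept-3-en-2-one
Conditions: 48% aq. HF, MeCN, 0 °C to rt
Reagents that add atoms: water, O
Why: Acid hydrolysis of the allylic ketal through its conjugated oxocarbenium ion releases the C9 enone and the auxiliary diol under conditions that the electron-poor epoxy ketone, the tertiary alcohol and the alkyne should tolerate.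

**Step 6**
Reactants: 11 (1S,5S,6R)-5-hydroxy-5-(oct-2-yn-1-yl)-7-oxabicyclo[4.1.0]hept-3-en-2-one
Product: 12 (1S,5S,6R)-5-(oct-2-yn-1-yl)-5-(trifluoroacetoxy)-7-oxabicyclo[4.1.0]hept-3-en-2-one
Conditions: (CF3CO)2O, pyridine, CH2Cl2, −20 to 0 °C
Reagents that add atoms: trifluoroacetic anhydride, O=C(OC(=O)C(F)(F)F)C(F)(F)F
Why: O-Acylation of the hindered tertiary alcohol by the very reactive anhydride gives the ester that shuts down semipinacol migration from C12 in step 9, keeps the hydroxyl from attacking a bromine-activated triple bond in step 7, and is later removable by mild base.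

**Step 7**
Reactants: 12 (1S,5S,6R)-5-(oct-2-yn-1-yl)-5-(trifluoroacetoxy)-7-oxabicyclo[4.1.0]hept-3-en-2-one
Product: 14 (1S,5S,6R)-3-bromo-5-(oct-2-yn-1-yl)-5-(trifluoroacetoxy)-7-oxabicyclo[4.1.0]hept-3-en-2-one, via 3,4-dibromo ketone 13 (not isolated)
Conditions: Br2 (1.0 equiv), CH2Cl2, −78 to −40 °C; Et3N, −78 to 0 °C
Reagents that add atoms: bromine, BrBr
Why: Bromine addition to the enone followed by E1cB loss of HBr (the acidic hydrogen is on C10, so bromine stays there) is the standard α-bromination of enones, and at low temperature with one equivalent the conjugated C10=C11 bond should be consumed before the dialkyl alkyne, whose bromination is intrinsically slow.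

**Step 8**
Reactants: 14 (1S,5S,6R)-3-bromo-5-(oct-2-yn-1-yl)-5-(trifluoroacetoxy)-7-oxabicyclo[4.1.0]hept-3-en-2-one
Product: 15 (1S,5S,6R)-3-bromo-5-[(2Z)-oct-2-en-1-yl]-5-(trifluoroacetoxy)-7-oxabicyclo[4.1.0]hept-3-en-2-one
Conditions: H2 (1 atm), Pd/CaCO3 poisoned with Pb(OAc)2, quinoline, EtOAc, 0 °C, stopped after one equivalent of H2
Reagents that add atoms: none
Why: Lindlar semihydrogenation delivers H2 syn to the alkyne on Pd/CaCO3–Pb(OAc)2 and gives the 14Z alkene, while the poisoned surface should leave the electron-poor bromoalkene, the C–Br bond and the epoxide untouched.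

**Step 9**
Reactants: 15 (1S,5S,6R)-3-bromo-5-[(2Z)-oct-2-en-1-yl]-5-(trifluoroacetoxy)-7-oxabicyclo[4.1.0]hept-3-en-2-one
Product: 17 (4S)-2-bromo-5-[(Z)-hydroxymethylidene]-4-[(2Z)-oct-2-en-1-yl]-4-(trifluoroacetoxy)cyclopent-2-en-1-one, via formyl ketone tautomer 16 (not isolated)
Conditions: BF3·OEt2 (1.1 equiv), CH2Cl2, −78 to −20 °C; pH 7 buffer
Reagents that add atoms: none
Why: BF3 binds the epoxide oxygen, the C8–O bond (β to the ketone; the C7–O bond is held by the adjacent carbonyl) lengthens, and the acyl carbon C9 shifts from C7 to C8 anti to the departing oxygen while C7 becomes a formyl carbon; 16 then enolises to the internally hydrogen-bonded (Z)-hydroxymethylidene ketone 17. The closest known reaction is the Lewis acid-induced acyl-migration rearrangement of α,β-epoxy ketones to 1,3-dicarbonyl compounds, which contracts 2,3-epoxycyclohexanones to 2-formylcyclopentanones. The ring C8–C12 is closed by this suprafacial 1,2-shift of a ring bond (ring contraction forming C8–C9), not by cyclisation of a chain. No stereocentre is created in the isolated product: C8 becomes trigonal on enolisation, C12 and the 14Z alkene are untouched, and the enol oxygen sits cis to C9 because of the hydrogen bond. The step needs the acyl shift to beat hydride shift from C7, semipinacol shift of C13 or C11 from C12, and capture of C8 by a neighbouring group; the trifluoroacetate makes C12 a poor migration origin, lies syn to the epoxide so it cannot open it from the back, and the side chain carries no heteroatom nucleophile. Low temperature in a non-nucleophilic solvent should limit fluorohydrin formation.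

**Step 10**
Reactants: 17 (4S)-2-bromo-5-[(Z)-hydroxymethylidene]-4-[(2Z)-oct-2-en-1-yl]-4-(trifluoroacetoxy)cyclopent-2-en-1-one
Product: 19 (4S)-2-bromo-4-[(2Z)-oct-2-en-1-yl]-4-(trifluoroacetoxy)-5-[(Z)-(trifluoromethanesulfonyloxy)methylidene]cyclopent-2-en-1-one, via lithium enolate 18 (not isolated)
Conditions: LiN(SiMe3)2 (1.05 equiv), toluene/Et2O, −78 °C; Tf2O (1.1 equiv), −78 °C
Reagents that add atoms: trifluoromethanesulfonic anhydride, O=S(=O)(OS(=O)(=O)C(F)(F)F)C(F)(F)F
Why: Chelation-controlled enol triflate formation, in which the lithium enolate of the 1,3-dicarbonyl unit is held as the six-membered (Z)-chelate and is sulfonylated at −78 °C on the less hindered formyl-derived oxygen faster than it can expel the trifluoroacetate, giving the triflate with oxygen cis to C9.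

**Step 11**
Reactants: 20 methyl hex-5-ynoate
Product: 21 methyl (5E)-6-(4,4,5,5-tetramethyl-1,3,2-dioxaborolan-2-yl)hex-5-enoate
Conditions: pinacolborane (1.1 equiv), Cp2Zr(H)Cl (5 mol %), Et3N (10 mol %), neat, 60 °C
Reagents that add atoms: pinacolborane, B1OC(C)(C)C(C)(C)O1
Why: Cp2Zr(H)Cl-catalysed hydroboration of the terminal alkyne is a syn addition with boron at the terminal carbon and gives the (E)-alkenylboronate without reducing the ester.

**Step 12**
Reactants: 19 (4S)-2-bromo-4-[(2Z)-oct-2-en-1-yl]-4-(trifluoroacetoxy)-5-[(Z)-(trifluoromethanesulfonyloxy)methylidene]cyclopent-2-en-1-one; 21 methyl (5E)-6-(4,4,5,5-tetramethyl-1,3,2-dioxaborolan-2-yl)hex-5-enoate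
Product: 23 methyl (5E,7Z,12S,14Z)-10-bromo-12-hydroxy-9-oxoprosta-5,7,10,14-tetraen-1-oate (target), via 12-O-trifluoroacetyl coupling product 22 (not isolated)
Conditions: PdCl2(dppf) (5 mol %), K3PO4 (2 M aq., 3 equiv), THF, 0 °C to rt
Reagents that add atoms: none
Why: Suzuki–Miyaura coupling in which zerovalent palladium carrying a chelating diphosphine should insert into the vinylogous acyl triflate at C7 faster than into the C10–Br bond, transmetalation and reductive elimination keep both alkene geometries (7Z, 5E), and the aqueous phosphate hydrolyses the labile tertiary trifluoroacetate to the free C12 alcohol in the same flask.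

**Compound list**

1 | 4,4-dimethoxycyclohexa-2,5-dien-1-one | COC1(OC)C=CC(=O)C=C1 | starting material
2 | (2R,4R)-pentane-2,4-diol | C[C@@H](O)C[C@@H](C)O | starting material
3 | (2R,4R)-2,4-dimethyl-1,5-dioxaspiro[5.5]undeca-7,10-dien-9-one | C[C@@H]1C[C@@H](C)OC2(O1)C=CC(=O)C=C2 | intermediate
4 | (1R,6S)-5,5-[(2R,4R)-pentane-2,4-diylbis(oxy)]-7-oxabicyclo[4.1.0]hept-3-en-2-one (C12 ketone, C7/C8 epoxide, C9 ketal) | O=C1C=CC2(O[C@H](C)C[C@@H](C)O2)[C@H]3O[C@@H]13 | intermediate
5 | 3-bromoprop-1-yne (propargyl bromide) | BrCC#C | starting material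
6 | propa-1,2-dienylzinc bromide (allenylzinc bromide) | C=C=C[Zn]Br | intermediate (not isolated)
7 | (1R,2S,6S)-2-(prop-2-yn-1-yl)-5,5-[(2R,4R)-pentane-2,4-diylbis(oxy)]-7-oxabicyclo[4.1.0]hept-3-en-2-ol (hydroxyl cis to the epoxide) | C#CC[C@]1(O)C=CC2(O[C@H](C)C[C@@H](C)O2)[C@H]3O[C@@H]13 | intermediate
8 | 1-iodopentane | CCCCCI | starting material
9 | dilithium alkoxide acetylide of 7 | [Li+].[Li+].[C-]#CC[C@]1([O-])C=CC2(O[C@H](C)C[C@@H](C)O2)[C@H]3O[C@@H]13 | intermediate (not isolated)
10 | (1R,2S,6S)-2-(oct-2-yn-1-yl)-5,5-[(2R,4R)-pentane-2,4-diylbis(oxy)]-7-oxabicyclo[4.1.0]hept-3-en-2-ol | CCCCCC#CC[C@]1(O)C=CC2(O[C@H](C)C[C@@H](C)O2)[C@H]3O[C@@H]13 | intermediate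
11 | (1S,5S,6R)-5-hydroxy-5-(oct-2-yn-1-yl)-7-oxabicyclo[4.1.0]hept-3-en-2-one | CCCCCC#CC[C@]1(O)C=CC(=O)[C@H]2O[C@@H]12 | intermediate
12 | (1S,5S,6R)-5-(oct-2-yn-1-yl)-5-(trifluoroacetoxy)-7-oxabicyclo[4.1.0]hept-3-en-2-one | CCCCCC#CC[C@]1(OC(=O)C(F)(F)F)C=CC(=O)[C@H]2O[C@@H]12 | intermediate
13 | 3,4-dibromo ketone from anti addition of Br2 to 12 (epoxide and quaternary centre as in 12; the two CHBr centres as formed) | CCCCCC#CC[C@]1(OC(=O)C(F)(F)F)C(Br)C(Br)C(=O)[C@H]2O[C@@H]12 | intermediate (not isolated)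
14 | (1S,5S,6R)-3-bromo-5-(oct-2-yn-1-yl)-5-(trifluoroacetoxy)-7-oxabicyclo[4.1.0]hept-3-en-2-one | CCCCCC#CC[C@]1(OC(=O)C(F)(F)F)C=C(Br)C(=O)[C@H]2O[C@@H]12 | intermediate
15 | (1S,5S,6R)-3-bromo-5-[(2Z)-oct-2-en-1-yl]-5-(trifluoroacetoxy)-7-oxabicyclo[4.1.0]hept-3-en-2-one (ester syn to the epoxide; precursor of the key step) | CCCCC/C=C\C[C@]1(OC(=O)C(F)(F)F)C=C(Br)C(=O)[C@H]2O[C@@H]12 | intermediate
16 | 3-bromo-5-[(2Z)-oct-2-en-1-yl]-2-oxo-5-(trifluoroacetoxy)cyclopent-3-ene-1-carbaldehyde (formyl ketone tautomer of 17; C8 formed with inversion, lost on enolisation) | CCCCC/C=C\C[C@]1(OC(=O)C(F)(F)F)C=C(Br)C(=O)[C@H]1C=O | intermediate (not isolated)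
17 | (4S)-2-bromo-5-[(Z)-hydroxymethylidene]-4-[(2Z)-oct-2-en-1-yl]-4-(trifluoroacetoxy)cyclopent-2-en-1-one (product of the key step) | CCCCC/C=C\C[C@]1(OC(=O)C(F)(F)F)C=C(Br)C(=O)/C1=C\O | intermediate
18 | lithium (Z)-enolate of 17 | CCCCC/C=C\C[C@]1(OC(=O)C(F)(F)F)C=C(Br)C(=O)/C1=C\[O-].[Li+] | intermediate (not isolated)
19 | (4S)-2-bromo-4-[(2Z)-oct-2-en-1-yl]-4-(trifluoroacetoxy)-5-[(Z)-(trifluoromethanesulfonyloxy)methylidene]cyclopent-2-en-1-one | CCCCC/C=C\C[C@]1(OC(=O)C(F)(F)F)C=C(Br)C(=O)/C1=C\OS(=O)(=O)C(F)(F)F | intermediate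
20 | methyl hex-5-ynoate | C#CCCCC(=O)OC | starting material
21 | methyl (5E)-6-(4,4,5,5-tetramethyl-1,3,2-dioxaborolan-2-yl)hex-5-enoate | COC(=O)CCC/C=C/B1OC(C)(C)C(C)(C)O1 | intermediate
22 | methyl (5E,7Z,12S,14Z)-10-bromo-9-oxo-12-(trifluoroacetoxy)prosta-5,7,10,14-tetraen-1-oate | CCCCC/C=C\C[C@]1(OC(=O)C(F)(F)F)C=C(Br)C(=O)/C1=C\C=C\CCCC(=O)OC | intermediate (not isolated)
23 | methyl (5E,7Z,12S,14Z)-10-bromo-12-hydroxy-9-oxoprosta-5,7,10,14-tetraen-1-oate | CCCCC/C=C\C[C@]1(O)C=C(Br)C(=O)/C1=C\C=C\CCCC(=O)OC | target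

**Step count**

Total: 12 steps. Longest linear sequence: 11 steps (steps 1–10 and 12); step 11 is a one-step branch.

**Steps most likely to fail**

Step 9. Ionisation of the C8–O bond is slowed by the acyloxy-bearing C12 beside it, and the bromine-bearing enoyl carbon is a reluctant migrating group. Hydride shift from C7 (towards the 1,2-dione) or opening of the epoxide by fluoride could then take over. The fallback runs the contraction before the bromination, on the unbrominated enone, whose acyl carbon should migrate more readily. It sets out from 12. BF3·OEt2 should give (4S)-5-[(Z)-hydroxymethylidene]-4-(oct-2-yn-1-yl)-4-(trifluoroacetoxy)cyclopent-2-en-1-one F1. LiN(SiMe3)2 then Tf2O should give its (Z)-enol triflate F2. Br2 followed by i-Pr2NEt should give the 2-bromo enol triflate F3. Semihydrogenation over Pd/CaCO3 poisoned with Pb(OAc)2 comes back to the route at 19.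

Step 7. Addition of bromine to the triple bond in competition with the enone would consume the masked alkene. The fallback makes the (Z)-alkene by Wittig olefination after the bromination, so that the enone is the only π bond present when bromine is used. It sets out from 4. Commercial (1,3-dioxolan-2-ylmethyl)magnesium bromide (THF, −78 °C) should add anti to the epoxide to give the acetal carbinol (1R,2S,6S)-2-(1,3-dioxolan-2-ylmethyl)-5,5-[(2R,4R)-pentane-2,4-diylbis(oxy)]-7-oxabicyclo[4.1.0]hept-3-en-2-ol F4. Aqueous HF in MeCN should remove both acetals to give (1S,5S,6R)-5-hydroxy-5-(2-oxoethyl)-7-oxabicyclo[4.1.0]hept-3-en-2-one F5. Br2 then Et3N should give its 3-bromo derivative F6. Hexylidenetriphenylphosphorane F7 (from hexyltriphenylphosphonium bromide and NaN(SiMe3)2, THF, −78 °C, salt-free) should give (1S,5S,6R)-3-bromo-5-hydroxy-5-[(2Z)-oct-2-en-1-yl]-7-oxabicyclo[4.1.0]hept-3-en-2-one F8. (CF3CO)2O/pyridine comes back to the route at 15. The aldehyde stages must be handled cold and briefly, because the hydrated aldehyde can add to the enone.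

Step 12. Oxidative addition at C10–Br in competition with the triflate, or Z-to-E isomerisation of the β-acyl alkenylpalladium intermediate in the basic aqueous medium, would erode the coupling. The fallback is a neutral, chloride-promoted Stille coupling, conditions under which triflates react ahead of bromides. It sets out from 20 and 19. Radical hydrostannation of 20 (Bu3SnH, AIBN, 80 °C) should give methyl (5E)-6-(tributylstannyl)hex-5-enoate F9. Coupling of F9 with 19 (PdCl2(PPh3)2, LiCl, DMF, rt) should give 22, which is now isolated. KHCO3 in MeOH at 0 °C cleaves the trifluoroacetate and comes back to the route at 23.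

**Further compounds**

F1 | step 9 | (4S)-5-[(Z)-hydroxymethylidene]-4-(oct-2-yn-1-yl)-4-(trifluoroacetoxy)cyclopent-2-en-1-one | CCCCCC#CC[C@]1(OC(=O)C(F)(F)F)C=CC(=O)/C1=C\O
F2 | step 9 | (4S)-4-(oct-2-yn-1-yl)-4-(trifluoroacetoxy)-5-[(Z)-(trifluoromethanesulfonyloxy)methylidene]cyclopent-2-en-1-one | CCCCCC#CC[C@]1(OC(=O)C(F)(F)F)C=CC(=O)/C1=C\OS(=O)(=O)C(F)(F)F
F3 | step 9 | (4S)-2-bromo-4-(oct-2-yn-1-yl)-4-(trifluoroacetoxy)-5-[(Z)-(trifluoromethanesulfonyloxy)methylidene]cyclopent-2-en-1-one | CCCCCC#CC[C@]1(OC(=O)C(F)(F)F)C=C(Br)C(=O)/C1=C\OS(=O)(=O)C(F)(F)F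
F4 | step 7 | (1R,2S,6S)-2-(1,3-dioxolan-2-ylmethyl)-5,5-[(2R,4R)-pentane-2,4-diylbis(oxy)]-7-oxabicyclo[4.1.0]hept-3-en-2-ol | C(C1OCCO1)[C@]2(O)C=CC3(O[C@H](C)C[C@@H](C)O3)[C@H]4O[C@@H]24
F5 | step 7 | (1S,5S,6R)-5-hydroxy-5-(2-oxoethyl)-7-oxabicyclo[4.1.0]hept-3-en-2-one | O=CC[C@]1(O)C=CC(=O)[C@H]2O[C@@H]12
F6 | step 7 | (1S,5S,6R)-3-bromo-5-hydroxy-5-(2-oxoethyl)-7-oxabicyclo[4.1.0]hept-3-en-2-one | O=CC[C@]1(O)C=C(Br)C(=O)[C@H]2O[C@@H]12
F7 | step 7 | hexylidenetriphenylphosphorane | CCCCCC=P(c1ccccc1)(c1ccccc1)c1ccccc1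
F8 | step 7 | (1S,5S,6R)-3-bromo-5-hydroxy-5-[(2Z)-oct-2-en-1-yl]-7-oxabicyclo[4.1.0]hept-3-en-2-one | CCCCC/C=C\C[C@]1(O)C=C(Br)C(=O)[C@H]2O[C@@H]12
F9 | step 12 | methyl (5E)-6-(tributylstannyl)hex-5-enoate | COC(=O)CCC/C=C/[Sn](CCCC)(CCCC)CCCC
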